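**Retrosynthetic overview**

1. The target is traced back to its tri-O-isopropyl flavanone (BCl3 at the end), and that to a 5,7-diisopropoxy-6-(1-methylpiperidin-2-yl)chromone by catalyst-controlled conjugate arylation at C2.
2. Ring C comes from an o-acetyl aryl MOM ether made by ortho-lithiation of a 2-arylpiperidine whose aryl ring is still symmetric. Only the oxygen para to the piperidine is ever unmasked, so only it can become O1, which puts the piperidine at C6 and not C8.
3. The piperidine is opened at C2'–C3'. The strategy rests on C2', which is bonded to C6 of ring A (benzylic) and to nitrogen: in an N-Boc-N-(4-chlorobutyl)benzylamine it can be deprotonated enantioselectively and alkylated by the tethered C3'–C6' chain.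
4. The cyclization precursor is reached in four steps from 2,4,6-trihydroxybenzaldehyde and 4-aminobutan-1-ol.
5. Ring order: ring A is bought, the piperidine closes in step 5, ring C closes in step 10, ring B is attached in step 11.

Key step: step 5

Assumption: (−)-sparteine is taken to give the 2'S piperidine, as it gives (S)-N-Boc-2-arylpyrrolidines (same CIP order N > aryl > CH2); if the sense proves opposite on this arene, (+)-sparteine is used in step 5 and nothing else changes.

**Route**

Step 1
Reactants: 1 2,4,6-trihydroxybenzaldehyde; 2 chlorotri(propan-2-yl)silane (TIPSCl)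
Product: 3 2,6-dihydroxy-4-[(triisopropylsilyl)oxy]benzaldehyde
Conditions: TIPSCl (1.05 equiv), imidazole, DMF, −20 to 0 °C
Reagents that add atoms: chlorotri(propan-2-yl)silane 2, CC(C)[Si](Cl)(C(C)C)C(C)C
Why: Chemoselective O-silylation, since the 4-OH is the most acidic hydroxyl (para to the formyl group) and the only one neither hydrogen-bonded to nor flanked by the formyl group, so one equivalent of the bulky chlorosilane at low temperature should react there first.

Step 2
Reactants: 3 2,6-dihydroxy-4-[(triisopropylsilyl)oxy]benzaldehyde; 4 propan-2-ol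
Product: 5 2,6-diisopropoxy-4-[(triisopropylsilyl)oxy]benzaldehyde
Conditions: i-PrOH, PPh3, DIAD (3 equiv each), THF, 0 to 40 °C
Reagents that add atoms: propan-2-ol 4, CC(C)O
Why: Double Mitsunobu etherification, in which the acidic formyl-conjugated phenols protonate the betaine and displace the activated propan-2-ol under neutral conditions that spare the aryl silyl ether para to the aldehyde, which a carbonate-mediated alkylation would put at risk.

Step 3
Reactants: 5 2,6-diisopropoxy-4-[(triisopropylsilyl)oxy]benzaldehyde; 6 4-aminobutan-1-ol; 7 di-tert-butyl dicarbonate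
Product: 10 tert-butyl N-(4-hydroxybutyl)-N-{[2,6-diisopropoxy-4-(triisopropylsilyloxy)phenyl]methyl}carbamate, via imine 8 (not isolated), via amino alcohol 9 (not isolated)
Conditions: 6, 3 Å MS, CH2Cl2, rt; NaBH4, MeOH, 0 °C; then Boc2O, rt
Reagents that add atoms: 4-aminobutan-1-ol 6, NCCCCO; di-tert-butyl dicarbonate 7, CC(C)(C)OC(=O)OC(=O)OC(C)(C)C
Why: Reductive amination by way of the preformed imine 8 guarantees monoalkylation of the primary amine, and Boc2O then acylates the secondary amine 9 in preference to the primary alcohol in the absence of an acylation catalyst.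

Step 4
Reactants: 10 tert-butyl N-(4-hydroxybutyl)-N-{[2,6-diisopropoxy-4-(triisopropylsilyloxy)phenyl]methyl}carbamate; 11 methanesulfonyl chloride; 12 lithium chloride
Product: 14 tert-butyl N-(4-chlorobutyl)-N-{[2,6-diisopropoxy-4-(triisopropylsilyloxy)phenyl]methyl}carbamate, via mesylate 13 (not isolated)
Conditions: MsCl, Et3N, CH2Cl2, 0 °C; then LiCl, DMF, 45 °C
Reagents that add atoms: methanesulfonyl chloride 11, CS(=O)(=O)Cl (atoms in intermediate 13 only); lithium chloride 12, [Li+].[Cl-]
Why: Sulfonylation of the primary alcohol followed by SN2 displacement of mesylate by chloride (Finkelstein-type exchange), non-acidic conditions that leave the Boc group and the acid-labile trialkoxybenzyl–nitrogen bond intact, while the carbamate nitrogen is too weakly nucleophilic to close a pyrrolidine.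

Step 5
Reactants: 14 tert-butyl N-(4-chlorobutyl)-N-{[2,6-diisopropoxy-4-(triisopropylsilyloxy)phenyl]methyl}carbamate
Product: 16 tert-butyl (2S)-2-[2,6-diisopropoxy-4-(triisopropylsilyloxy)phenyl]piperidine-1-carboxylate, via benzylic organolithium 15 (not isolated)
Conditions: s-BuLi (1.3 equiv), (−)-sparteine (1.4 equiv), toluene, −78 °C; MeOH quench at −78 °C
Reagents that add atoms: none
Why: s-BuLi/(−)-sparteine binds to the Boc carbonyl and removes one of the two enantiotopic benzylic protons of 14 (complex-induced proximity effect), giving the dipole-stabilized α-amino benzylic organolithium 15, which displaces the primary chloride intramolecularly to form C2'–C3'. The closest known reaction type is the sparteine-mediated lithiation–cyclization of N-Boc-N-(ω-chloroalkyl)benzylamines to N-Boc-2-arylpyrrolidines and -piperidines. The piperidine closes in 6-exo-tet mode by SN2 attack of the benzylic carbanion on C3'. The C2' stereocentre is set by the chiral diamine in the deprotonation (reagent control) and should be kept because the sparteine-bound organolithium is expected to hold its configuration in toluene at −78 °C for as long as the ring closure needs. The step needs benzylic lithiation to win over lithiation of the ring C–H bonds, addition to the Boc carbonyl and attack at silicon: carbamate-directed benzylic deprotonation is fast at −78 °C, isopropoxy and silyloxy groups are weak ortho directors, and each ring hydrogen is flanked by an isopropoxy group and the bulky triisopropylsilyloxy group.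

Step 6
Reactants: 16 tert-butyl (2S)-2-[2,6-diisopropoxy-4-(triisopropylsilyloxy)phenyl]piperidine-1-carboxylate
Product: 17 tert-butyl (2S)-2-(4-hydroxy-2,6-diisopropoxyphenyl)piperidine-1-carboxylate
Conditions: Bu4NF, THF, 0 °C; aqueous work-up
Reagents that add atoms: none
Why: Fluoride attacks silicon and releases the phenoxide (driven by the strong Si–F bond), conditions to which the carbamate and the isopropyl ethers are inert.

Step 7
Reactants: 17 tert-butyl (2S)-2-(4-hydroxy-2,6-diisopropoxyphenyl)piperidine-1-carboxylate; 18 chloromethyl methyl ether (MOMCl)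
Product: 19 tert-butyl (2S)-2-[2,6-diisopropoxy-4-(methoxymethoxy)phenyl]piperidine-1-carboxylate
Conditions: NaH, MOMCl, THF–DMF, 0 °C
Reagents that add atoms: chloromethyl methyl ether 18, COCCl
Why: Williamson-type O-alkylation of the sodium phenoxide, carried out while nitrogen is still a carbamate so that MOMCl cannot quaternize it, installs the ortho-directing group needed in step 9.

Step 8
Reactants: 19 tert-butyl (2S)-2-[2,6-diisopropoxy-4-(methoxymethoxy)phenyl]piperidine-1-carboxylate
Product: 20 (2S)-2-[2,6-diisopropoxy-4-(methoxymethoxy)phenyl]-1-methylpiperidine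
Conditions: LiAlH4, THF, reflux; aqueous NaOH work-up
Reagents that add atoms: none
Why: Hydride reduction of the carbamate to the N-methyl amine (formamide, then iminium, then amine) replaces an acidic Boc removal, which would ionize the 2,4,6-trioxygenated benzylic C–N bond, and does not touch C2'.

Step 9
Reactants: 20 (2S)-2-[2,6-diisopropoxy-4-(methoxymethoxy)phenyl]-1-methylpiperidine; 21 N-methoxy-N-methylacetamide
Product: 23 1-{2,4-diisopropoxy-6-(methoxymethoxy)-3-[(2S)-1-methylpiperidin-2-yl]phenyl}ethan-1-one, via aryllithium 22 (not isolated)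
Conditions: n-BuLi, THF, 0 °C; then MeC(O)N(OMe)Me, −78 to 0 °C; aqueous quench
Reagents that add atoms: N-methoxy-N-methylacetamide 21, CC(=O)N(C)OC
Why: Directed ortho-metalation at the ring C–H flanked by the MOM ether and an isopropoxy group (the two ring hydrogens are equivalent, so a single regioisomer is possible), followed by Weinreb ketone synthesis, whose chelated tetrahedral intermediate stops at the ketone.

Step 10
Reactants: 23 1-{2,4-diisopropoxy-6-(methoxymethoxy)-3-[(2S)-1-methylpiperidin-2-yl]phenyl}ethan-1-one; 24 N,N-dimethylformamide dimethyl acetal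
Product: 27 5,7-diisopropoxy-6-[(2S)-1-methylpiperidin-2-yl]-4H-chromen-4-one, via MOM enaminone 25 (not isolated), via hydroxy enaminone 26 (not isolated)
Conditions: Me2NCH(OMe)2, toluene, 100 °C; then HCl, MeOH, 50 °C; NaHCO3 work-up
Reagents that add atoms: N,N-dimethylformamide dimethyl acetal 24, COC(OC)N(C)C
Why: Condensation of the acetyl methyl group with the amide acetal gives enaminone 25, acid then removes the MOM group and the freed phenol of 26 adds to the β-carbon and expels dimethylamine (standard chromone synthesis), so that the only oxygen ever unmasked, the one para to the piperidine, becomes O1 and the piperidine sits at C6.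

Step 11
Reactants: 27 5,7-diisopropoxy-6-[(2S)-1-methylpiperidin-2-yl]-4H-chromen-4-one; 28 (4-isopropoxyphenyl)boronic acid
Product: 29 (2S)-5,7-diisopropoxy-2-(4-isopropoxyphenyl)-6-[(2S)-1-methylpiperidin-2-yl]chroman-4-one
Conditions: 27 as its CF3CO2H salt, 28 (2.5 equiv), Pd(OCOCF3)2 (10 mol %), (R)-4-tert-butyl-2-(pyridin-2-yl)-4,5-dihydrooxazole ((R)-t-BuPyOX, 12 mol %), NH4PF6, H2O, ClCH2CH2Cl, 60 °C; NaHCO3 work-up
Reagents that add atoms: (4-isopropoxyphenyl)boronic acid 28, CC(C)Oc1ccc(B(O)O)cc1
Why: Asymmetric conjugate addition of an arylboronic acid to a chromone catalysed by a cationic divalent palladium–pyridinooxazoline complex (transmetalation, enantiodetermining insertion of C2=C3 into the aryl–palladium bond, protonation of the enolate), in which the ligand sets C2 (the (R)-ligand is chosen for 2S by analogy with the (S)-ligand/(R)-product correlation of cyclic enones, the remote C2' centre exerting no useful bias) and the amine is kept protonated so that it does not bind palladium.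

Step 12
Reactants: 29 (2S)-5,7-diisopropoxy-2-(4-isopropoxyphenyl)-6-[(2S)-1-methylpiperidin-2-yl]chroman-4-one
Product: 30 (2S)-5,7-dihydroxy-2-(4-hydroxyphenyl)-6-[(2S)-1-methylpiperidin-2-yl]chroman-4-one (target)
Conditions: BCl3 (8 equiv), CH2Cl2, −78 to 0 °C; MeOH, then aqueous NaHCO3
Reagents that add atoms: none
Why: BCl3 cleaves aryl isopropyl ethers (chloride removes the isopropyl group from the boron-coordinated oxygen, fastest at the chelated 5-position) at temperatures low enough that neither the C2–O1 bond of the flavanone nor the benzylic C2'–N bond should ionize, so both stereocentres are expected to be retained.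

**Compound list**

1 | 2,4,6-trihydroxybenzaldehyde | O=Cc1c(O)cc(O)cc1O | starting material
2 | chlorotri(propan-2-yl)silane (TIPSCl) | CC(C)[Si](Cl)(C(C)C)C(C)C | starting material
3 | 2,6-dihydroxy-4-[(triisopropylsilyl)oxy]benzaldehyde | O=Cc1c(O)cc(O[Si](C(C)C)(C(C)C)C(C)C)cc1O | intermediate
4 | propan-2-ol | CC(C)O | starting material
5 | 2,6-diisopropoxy-4-[(triisopropylsilyl)oxy]benzaldehyde | O=Cc1c(OC(C)C)cc(O[Si](C(C)C)(C(C)C)C(C)C)cc1OC(C)C | intermediate
6 | 4-aminobutan-1-ol | NCCCCO | starting material
7 | di-tert-butyl dicarbonate | CC(C)(C)OC(=O)OC(=O)OC(C)(C)C | starting material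
8 | (E)-4-({[2,6-diisopropoxy-4-(triisopropylsilyloxy)phenyl]methylidene}amino)butan-1-ol (imine, not isolated) | OCCCC/N=C/c1c(OC(C)C)cc(O[Si](C(C)C)(C(C)C)C(C)C)cc1OC(C)C | intermediate
9 | 4-({[2,6-diisopropoxy-4-(triisopropylsilyloxy)phenyl]methyl}amino)butan-1-ol (not isolated) | OCCCCNCc1c(OC(C)C)cc(O[Si](C(C)C)(C(C)C)C(C)C)cc1OC(C)C | intermediate
10 | tert-butyl N-(4-hydroxybutyl)-N-{[2,6-diisopropoxy-4-(triisopropylsilyloxy)phenyl]methyl}carbamate | CC(C)(C)OC(=O)N(CCCCO)Cc1c(OC(C)C)cc(O[Si](C(C)C)(C(C)C)C(C)C)cc1OC(C)C | intermediate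
11 | methanesulfonyl chloride | CS(=O)(=O)Cl | starting material
12 | lithium chloride | [Li+].[Cl-] | starting material
13 | 4-{(tert-butoxycarbonyl){[2,6-diisopropoxy-4-(triisopropylsilyloxy)phenyl]methyl}amino}butyl methanesulfonate (not isolated) | CC(C)(C)OC(=O)N(CCCCOS(C)(=O)=O)Cc1c(OC(C)C)cc(O[Si](C(C)C)(C(C)C)C(C)C)cc1OC(C)C | intermediate
14 | tert-butyl N-(4-chlorobutyl)-N-{[2,6-diisopropoxy-4-(triisopropylsilyloxy)phenyl]methyl}carbamate | CC(C)(C)OC(=O)N(CCCCCl)Cc1c(OC(C)C)cc(O[Si](C(C)C)(C(C)C)C(C)C)cc1OC(C)C | intermediate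
15 | α-lithio derivative of 14 (lithium on the benzylic carbon, bound to (−)-sparteine; configuration at the lithiated carbon fixed by the diamine and not assigned here; not isolated) | CC(C)(C)OC(=O)N(CCCCCl)C([Li])c1c(OC(C)C)cc(O[Si](C(C)C)(C(C)C)C(C)C)cc1OC(C)C | intermediate
16 | tert-butyl (2S)-2-[2,6-diisopropoxy-4-(triisopropylsilyloxy)phenyl]piperidine-1-carboxylate | CC(C)(C)OC(=O)N1CCCC[C@H]1c1c(OC(C)C)cc(O[Si](C(C)C)(C(C)C)C(C)C)cc1OC(C)C | intermediate
17 | tert-butyl (2S)-2-(4-hydroxy-2,6-diisopropoxyphenyl)piperidine-1-carboxylate | CC(C)(C)OC(=O)N1CCCC[C@H]1c1c(OC(C)C)cc(O)cc1OC(C)C | intermediate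
18 | chloromethyl methyl ether | COCCl | starting material
19 | tert-butyl (2S)-2-[2,6-diisopropoxy-4-(methoxymethoxy)phenyl]piperidine-1-carboxylate | CC(C)(C)OC(=O)N1CCCC[C@H]1c1c(OC(C)C)cc(OCOC)cc1OC(C)C | intermediate
20 | (2S)-2-[2,6-diisopropoxy-4-(methoxymethoxy)phenyl]-1-methylpiperidine | CN1CCCC[C@H]1c1c(OC(C)C)cc(OCOC)cc1OC(C)C | intermediate
21 | N-methoxy-N-methylacetamide | CC(=O)N(C)OC | starting material
22 | aryllithium from 20, lithium on the ring carbon between the MOM ether and an isopropoxy group (not isolated) | CN1CCCC[C@H]1c1c(OC(C)C)cc(OCOC)c([Li])c1OC(C)C | intermediate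
23 | 1-{2,4-diisopropoxy-6-(methoxymethoxy)-3-[(2S)-1-methylpiperidin-2-yl]phenyl}ethan-1-one | CN1CCCC[C@H]1c1c(OC(C)C)cc(OCOC)c(C(C)=O)c1OC(C)C | intermediate
24 | N,N-dimethylformamide dimethyl acetal | COC(OC)N(C)C | starting material
25 | (E)-3-(dimethylamino)-1-{2,4-diisopropoxy-6-(methoxymethoxy)-3-[(2S)-1-methylpiperidin-2-yl]phenyl}prop-2-en-1-one (not isolated) | CN1CCCC[C@H]1c1c(OC(C)C)cc(OCOC)c(C(=O)/C=C/N(C)C)c1OC(C)C | intermediate
26 | (E)-3-(dimethylamino)-1-{6-hydroxy-2,4-diisopropoxy-3-[(2S)-1-methylpiperidin-2-yl]phenyl}prop-2-en-1-one (not isolated) | CN1CCCC[C@H]1c1c(OC(C)C)cc(O)c(C(=O)/C=C/N(C)C)c1OC(C)C | intermediate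
27 | 5,7-diisopropoxy-6-[(2S)-1-methylpiperidin-2-yl]-4H-chromen-4-one | CN1CCCC[C@H]1c1c(OC(C)C)cc2occc(=O)c2c1OC(C)C | intermediate
28 | (4-isopropoxyphenyl)boronic acid | CC(C)Oc1ccc(B(O)O)cc1 | starting material
29 | (2S)-5,7-diisopropoxy-2-(4-isopropoxyphenyl)-6-[(2S)-1-methylpiperidin-2-yl]chroman-4-one | CN1CCCC[C@H]1c1c(OC(C)C)cc2c(c1OC(C)C)C(=O)C[C@@H](c1ccc(OC(C)C)cc1)O2 | intermediate
30 | (2S)-5,7-dihydroxy-2-(4-hydroxyphenyl)-6-[(2S)-1-methylpiperidin-2-yl]chroman-4-one | CN1CCCC[C@H]1c1c(O)cc2c(c1O)C(=O)C[C@@H](c1ccc(O)cc1)O2 | target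

**Step count and risks**

Total step count: 12. Longest linear sequence: 12 steps (1 to 30).

Steps most likely to fail:

1. Step 5 (key step). What may go wrong: deprotonation of a ring C–H bond instead of the benzylic position, or a 6-exo ring closure slow enough for the organolithium to lose configuration before it alkylates, so that the piperidine forms in low yield or low enantiomeric purity. Fallback, which replaces asymmetric deprotonation by auxiliary-controlled addition, sets out from aldehyde 5. Condensation with (R)-2-methylpropane-2-sulfinamide (Ti(OEt)4, THF, 60 °C) should give the (R,E)-N-sulfinyl aldimine F1. The Grignard reagent 4-chlorobutylmagnesium bromide F2, prepared from 1-bromo-4-chlorobutane and Mg in THF, is added in CH2Cl2 at −48 °C, where the chelated chair transition state should deliver the chain to the face that gives the (S)-configured sulfinamide F3, the minor diastereomer being removable by chromatography. KN(SiMe3)2 in THF closes the ring by N-alkylation to the N-sulfinylpiperidine F4, brief HCl/MeOH at 0 °C removes the sulfinyl group to give the free (2S)-piperidine F5, and Boc2O brings the sequence back to the route at compound 16.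

2. Step 11. What may go wrong: inhibition of the palladium catalyst by the amine, slow insertion into the electron-rich chromone with competing protodeboronation of the boronic acid, or insufficient facial selectivity at C2. Fallback, which builds ring C by oxa-Michael closure of a chalcone and relies on separation of diastereomers, sets out from ketone 23. Claisen–Schmidt condensation with 4-isopropoxybenzaldehyde (KOH, EtOH, rt) should give the MOM-protected chalcone F6, and HCl in MeOH at rt removes the MOM group to give the 2'-hydroxychalcone F7. NaOAc in EtOH at reflux then closes ring C to flavanone 29 together with its (2R)-epimer F8. The two are diastereomers and are separated by chromatography, and F8 is returned to the same equilibrating conditions, so the sequence comes back to the route at compound 29.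

3. Step 12. What may go wrong: Lewis-acid-induced opening of ring C at the C2–O1 bond with loss of configuration at C2, or incomplete cleavage of the two non-chelated isopropyl ethers at the low temperature that protects the stereocentres. Fallback, which moves the dealkylation ahead of the creation of C2 and ends with a fluoride deprotection, sets out from chromone 27. BCl3 (CH2Cl2, −78 to 0 °C) at the chromone stage, where there is no C2 stereocentre to lose, should give the 5,7-dihydroxychromone F9. TBSCl and imidazole silylate the 7-OH and leave the chelated 5-OH free, giving the 7-O-silyl chromone F10. Conjugate arylation as in step 11 with [4-(tert-butyldimethylsilyloxy)phenyl]boronic acid gives the bis-silyl flavanone F11, and Et3N·3HF in THF at 0 °C removes both silyl groups under buffered conditions, so the sequence comes back to the route at compound 30.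

**Further compounds**

F1 | step 5 | (R,E)-N-{[2,6-diisopropoxy-4-(triisopropylsilyloxy)phenyl]methylidene}-2-methylpropane-2-sulfinamide | CC(C)(C)[S@@](=O)/N=C/c1c(OC(C)C)cc(O[Si](C(C)C)(C(C)C)C(C)C)cc1OC(C)C
F2 | step 5 | 4-chlorobutylmagnesium bromide | ClCCCC[Mg]Br
F3 | step 5 | (R)-N-{(1S)-5-chloro-1-[2,6-diisopropoxy-4-(triisopropylsilyloxy)phenyl]pentyl}-2-methylpropane-2-sulfinamide | CC(C)(C)[S@@](=O)N[C@@H](CCCCCl)c1c(OC(C)C)cc(O[Si](C(C)C)(C(C)C)C(C)C)cc1OC(C)C
F4 | step 5 | (2S)-1-[(R)-tert-butylsulfinyl]-2-[2,6-diisopropoxy-4-(triisopropylsilyloxy)phenyl]piperidine | CC(C)(C)[S@@](=O)N1CCCC[C@H]1c1c(OC(C)C)cc(O[Si](C(C)C)(C(C)C)C(C)C)cc1OC(C)C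
F5 | step 5 | (2S)-2-[2,6-diisopropoxy-4-(triisopropylsilyloxy)phenyl]piperidine | N1CCCC[C@H]1c1c(OC(C)C)cc(O[Si](C(C)C)(C(C)C)C(C)C)cc1OC(C)C
F6 | step 11 | (E)-1-{2,4-diisopropoxy-6-(methoxymethoxy)-3-[(2S)-1-methylpiperidin-2-yl]phenyl}-3-(4-isopropoxyphenyl)prop-2-en-1-one | CN1CCCC[C@H]1c1c(OC(C)C)cc(OCOC)c(C(=O)/C=C/c2ccc(OC(C)C)cc2)c1OC(C)C
F7 | step 11 | (E)-1-{6-hydroxy-2,4-diisopropoxy-3-[(2S)-1-methylpiperidin-2-yl]phenyl}-3-(4-isopropoxyphenyl)prop-2-en-1-one | CN1CCCC[C@H]1c1c(OC(C)C)cc(O)c(C(=O)/C=C/c2ccc(OC(C)C)cc2)c1OC(C)C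
F8 | step 11 | (2R)-5,7-diisopropoxy-2-(4-isopropoxyphenyl)-6-[(2S)-1-methylpiperidin-2-yl]chroman-4-one | CN1CCCC[C@H]1c1c(OC(C)C)cc2c(c1OC(C)C)C(=O)C[C@H](c1ccc(OC(C)C)cc1)O2
F9 | step 12 | 5,7-dihydroxy-6-[(2S)-1-methylpiperidin-2-yl]-4H-chromen-4-one | CN1CCCC[C@H]1c1c(O)cc2occc(=O)c2c1O
F10 | step 12 | 7-[(tert-butyldimethylsilyl)oxy]-5-hydroxy-6-[(2S)-1-methylpiperidin-2-yl]-4H-chromen-4-one | CN1CCCC[C@H]1c1c(O[Si](C)(C)C(C)(C)C)cc2occc(=O)c2c1O
F11 | step 12 | (2S)-7-[(tert-butyldimethylsilyl)oxy]-2-{4-[(tert-butyldimethylsilyl)oxy]phenyl}-5-hydroxy-6-[(2S)-1-methylpiperidin-2-yl]chroman-4-one | CN1CCCC[C@H]1c1c(O[Si](C)(C)C(C)(C)C)cc2c(c1O)C(=O)C[C@@H](c1ccc(O[Si](C)(C)C(C)(C)C)cc1)O2
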